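**The leftover.** You ask for a quick number on the green flask, and I start from its leftover L, the part of the charged substrates not yet read as product.

in all of them: left-handed substrate 24 mM; right-handed substrate 24 mM; gas 1.3 mM (held); racemization catalyst 1.2 mM
- green: precatalyst 3.1 mM; the very flask that is asked about, followed so far
- red: precatalyst 1.6 mM; run made earlier
- flask: precatalyst 3.1 mM; time 2.0 h

| run | time / min | left-handed product / % | right-handed product / % |
|---|---|---|---|
| green | 4.00 | 1.2 | 0.9 |
| green | 12.0 | 7.0 | 4.3 |
| green | 20.0 | 13.8 | 7.1 |
| green | 30.0 | 20.9 | 12.6 |
| green | 50.0 | 33.5 | 19.9 |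
| green | 60.0 | 37.9 | 23.9 |
| red | 6.00 | 1.0 | 0.2 |
| red | 15.0 | 6.5 | 3.6 |
| red | 30.0 | 13.6 | 6.6 |
| red | 50.0 | 21.8 | 12.5 |
| red | 60.0 | 26.3 | 14.6 |
| red | 80.0 | 33.0 | 19.5 |

(readings scatter by 0.5 percentage points)

- excess of left-handed product over right-handed product in the product at 6.0 min
- excess of left-handed product over right-handed product in the product at 2.0 h
- part of the left-handed substrate and right-handed substrate charged together that has reacted at 2.0 h

- free catalyst is single-handed; left-handed substrate and right-handed substrate are mirror images of each other, charged as a racemate, each of them at the stated concentration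
- at the start none of the gas is in solution
- an excess is below zero if the other one leads

**One constant.** In the green run L reads 79.1% at 20.0 min and 38.2% at 60.0 min. Suppose the same share of L goes each minute, a pseudo-first-order fall. Then the logarithm of their ratio, divided by the minutes between, gives 0.0182 /min; this k is the share of L lost per minute.

**Both ends.** The start is a separate matter: at 4.00 min the green run reads 2.10% reacted, less than the 7.02% that this k gives for a fall begun at time zero. Run back from 60.0 min, the line reaches the whole charge at a lag of 7.12 min, and that joins the two ends. So L = exp(−k(t − lag)), and I reckon 87.2% reacted at 2.0 h.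

**The excess.** The green excess of left-handed product reads 32.1% at 20.0 min and 22.7% at 60.0 min. I have no reckoning of my own for it.

**Your forecast.** It gives 30% at 6.0 min, then 20% and 87% reacted at 2.0 h, and it finds “rate is nearly proportional to precatalyst”.

**The result.** The green flask gives 31.6% at 6.0 min, then 18.9% and 88.0% reacted at 2.0 h, so the forecast stands within its margins.

    partner + free catalyst + left-handed substrate → free catalyst + left-handed product (k = 553 /M²/s)
    partner + free catalyst + right-handed substrate → free catalyst + right-handed product (k = 284 /M²/s)
    left-handed substrate + racemization catalyst ⇌ right-handed substrate + racemization catalyst, rate k3*[racemization catalyst]*[left-handed substrate] forward; the back reaction follows from the equilibrium constant (k = 0.138 /M/s)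
    gas ⇌ partner, rate k4*(csat - [partner]) (kL = 0.0498 /s)
    free catalyst ⇌ dormant form (K = 0.790, k = 9.33 × 10⁻⁴ /s)
    precatalyst ⇌ free catalyst (K = 0.370, k = 5.24 × 10⁻⁴ /s)

**Next flask.** The neighbouring flask has 5.3 mM of precatalyst, with the other charges and the time held. I scale k with precatalyst to 0.0311 /min and keep the lag, which puts L at 2.98% and the reacted part at 97.0%. That neighbouring flask gives 96.8% reacted at 2.0 h, with 1.8% of its charged left-handed substrate and 4.6% of its charged right-handed substrate still there.

The numbers in the tables are calculated with made-up constants, noise included.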